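The route rests on one disconnection of the 1,2-dioxolane ring: the O2–C3 bond and the exocyclic C1–C2 bond are made together. Because C3 is quaternary (ring oxygen O2, methyl, the C2 methylene and ring carbon C4), it can come from the inner carbon of a 2-methylallyl group, and the C2–palladium bond formed on ring closure has no β-hydrogen. A palladium-mediated peroxycarbonylation should therefore close the five-membered peroxide ring, set C3 and add the C1 carboxyl carbon in one operation. The precursor is the open-chain tertiary hydroperoxide 28 bearing the complete phenyl-diene chain and a methallyl group; its C–OOH centre arises by invertive perhydrolysis of an oxetane built from (R)-citronellal.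

Key step: step 18

Assumption: commercial (R)-citronellal of high enantiomeric purity is used (it is also one oxidation step from (R)-citronellol), and the carbinol centre made in step 5 is carried as both epimers until it is oxidised in step 16.
Numbering: C1–C17 are the chain atoms of the target acid (C1 carboxyl, C3 and C5 ring carbons, C7 the methyl-bearing carbon, C12=C13 and C16=C17 the E alkenes); the target is the 3S,5R,7R isomer, with the acetic acid arm and the C6 chain trans on the ring.

Step 1
Reactants: 1 (R)-citronellal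
Product: 2 (4R)-4,8-dimethylnon-7-en-1-yne
Conditions: MeC(O)C(N2)P(O)(OMe)2, K2CO3, MeOH, 0 °C → rt
Reagents that add atoms: dimethyl (1-diazo-2-oxopropyl)phosphonate, CC(=O)C(=[N+]=[N-])P(=O)(OC)OC
Why: Ohira–Bestmann (Seyferth–Gilbert) homologation turns the aldehyde into the terminal alkyne with one added carbon under mild carbonate conditions, and the methyl-bearing centre, being β to the carbonyl, cannot epimerise.

Step 2
Reactants: 2 (4R)-4,8-dimethylnon-7-en-1-yne
Product: 5 (2E,5R)-3,5,9-trimethyldeca-2,8-dien-1-ol, via alkenyldimethylalane 3 (not isolated), via lithium alanate 4 (not isolated)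
Conditions: AlMe3, Cp2ZrCl2 (20 mol %), CH2Cl2, 0 °C → rt; excess AlMe3 removed in vacuo; n-BuLi, THF–hexane, −78 °C; (CH2O)n, −78 °C → rt; aqueous work-up
Reagents that add atoms: trimethylaluminium, C[Al](C)C; formaldehyde (as paraformaldehyde), C=O
Why: Zirconium-catalysed carboalumination of the terminal alkyne (Negishi carboalumination) adds methyl and aluminium syn with methyl on the inner carbon, so only the E trisubstituted alkene forms, and the derived alanate adds to formaldehyde with retention of geometry while the remote trisubstituted alkene is inert.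

Step 3
Reactants: 5 (2E,5R)-3,5,9-trimethyldeca-2,8-dien-1-ol
Product: 6 [(2S,3S)-3-[(2R)-2,6-dimethylhept-5-en-1-yl]-3-methyloxiran-2-yl]methanol
Conditions: Ti(OiPr)4 (10 mol %), L-(+)-diethyl tartrate (12 mol %), t-BuOOH, 4 Å MS, CH2Cl2, −20 °C
Reagents that add atoms: tert-butyl hydroperoxide, CC(C)(C)OO
Why: Sharpless asymmetric epoxidation of an E-3-methyl allylic alcohol of the geraniol type: the titanium–L-(+)-tartrate catalyst delivers oxygen to one alkene face under reagent control to give the (2S,3S)-epoxide, which fixes the tertiary C–O centre that becomes C5, and the isolated alkene lacks the directing hydroxyl and is not touched.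

Step 4
Reactants: 6 [(2S,3S)-3-[(2R)-2,6-dimethylhept-5-en-1-yl]-3-methyloxiran-2-yl]methanol
Product: 7 (2R,3S)-3-[(2R)-2,6-dimethylhept-5-en-1-yl]-3-methyloxirane-2-carbaldehyde
Conditions: Dess–Martin periodinane, pyridine, CH2Cl2, 0 °C → rt
Reagents that add atoms: none
Why: Dess–Martin oxidation under buffered conditions converts the primary epoxy alcohol into the epoxy aldehyde without opening the epoxide or epimerising the α-carbon.

Step 5
Reactants: 7 (2R,3S)-3-[(2R)-2,6-dimethylhept-5-en-1-yl]-3-methyloxirane-2-carbaldehyde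
Product: 8 1-[(2S,3S)-3-[(2R)-2,6-dimethylhept-5-en-1-yl]-3-methyloxiran-2-yl]ethan-1-ol (both carbinol epimers)
Conditions: MeMgBr, Et2O, −78 °C; aqueous work-up
Reagents that add atoms: methylmagnesium bromide, C[Mg]Br
Why: Grignard addition to the aldehyde is far faster than attack on the trisubstituted epoxide; the new carbinol centre is not controlled and need not be, since it becomes the ketone carbon in step 16.

Step 6
Reactants: 8 1-[(2S,3S)-3-[(2R)-2,6-dimethylhept-5-en-1-yl]-3-methyloxiran-2-yl]ethan-1-ol
Product: 9 (4S,6R)-4,6,10-trimethylundec-9-ene-2,4-diol (both C2 epimers)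
Conditions: NaAlH2(OCH2CH2OMe)2, THF, 0 °C → rt; aq. potassium sodium tartrate
Reagents that add atoms: none
Why: Hydroxyl-directed hydride opening of a 2,3-epoxy alcohol: the alkoxyaluminate formed from the carbinol delivers hydride intramolecularly to the adjacent, less substituted epoxide carbon, giving the 1,3-diol and leaving the tertiary C–O bond and its configuration intact.

Step 7
Reactants: 9 (4S,6R)-4,6,10-trimethylundec-9-ene-2,4-diol
Product: 11 (2S)-2-[(2R)-2,6-dimethylhept-5-en-1-yl]-2,4-dimethyloxetane (both C4 epimers), via secondary mesylate 10 (not isolated)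
Conditions: MsCl, Et3N, CH2Cl2, −20 °C; then KOtBu, THF, 0 °C → rt
Reagents that add atoms: none
Why: The secondary hydroxyl is mesylated selectively over the hindered tertiary one and the tertiary alkoxide then displaces the mesylate in an intramolecular Williamson etherification (4-exo-tet), so the tertiary centre keeps its configuration because its C–O bond is never broken.

Step 8
Reactants: 11 (2S)-2-[(2R)-2,6-dimethylhept-5-en-1-yl]-2,4-dimethyloxetane
Product: 13 (4R)-5-[(2S)-2,4-dimethyloxetan-2-yl]-4-methylpentanal, via ozonide 12 (not isolated)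
Conditions: O3, CH2Cl2, −78 °C; then PPh3, −78 °C → rt
Reagents that add atoms: ozone, [O-][O+]=O
Why: Ozonolysis with reductive work-up cleaves the only alkene to the aldehyde, the oxetane being inert to ozone and to triphenylphosphine under these non-acidic conditions.

Step 9
Reactants: 13 (4R)-5-[(2S)-2,4-dimethyloxetan-2-yl]-4-methylpentanal
Product: 14 (2S)-2,4-dimethyl-2-[(2R)-2-methylhex-5-en-1-yl]oxetane
Conditions: Ph3PCH3Br, KOtBu, THF, 0 °C → rt
Reagents that add atoms: methyltriphenylphosphonium bromide, C[P+](c1ccccc1)(c1ccccc1)c1ccccc1.[Br-]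
Why: Wittig methylenation of an unhindered aldehyde gives the terminal alkene needed for hydroboration, and the basic conditions leave the acid-sensitive oxetane untouched.

Step 10
Reactants: 15 trimethyl(prop-1-yn-1-yl)silane; 16 cinnamyl chloride
Product: 18 trimethyl[(5E)-6-phenylhex-5-en-1-yn-1-yl]silane, via lithiated silylpropyne 17 (not isolated)
Conditions: n-BuLi, TMEDA, THF, −20 °C; then 16, −78 °C → rt
Reagents that add atoms: none
Why: Propargylic lithiation of the silylpropyne and SN2 alkylation at the primary allylic chloride join the two pieces, the silyl group steering reaction to the propargyl terminus and the E-styryl geometry being carried through unchanged.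

Step 11
Reactants: 18 trimethyl[(5E)-6-phenylhex-5-en-1-yn-1-yl]silane
Product: 19 [(1E)-hex-1-en-5-yn-1-yl]benzene
Conditions: K2CO3 (cat.), MeOH, rt
Reagents that add atoms: none
Why: Base-catalysed methanolysis of the alkynyl C–Si bond (protodesilylation) frees the terminal alkyne.

Step 12
Reactants: 19 [(1E)-hex-1-en-5-yn-1-yl]benzene
Product: 21 [(1E,5E)-6-iodohexa-1,5-dien-1-yl]benzene, via alkenylzirconocene chloride 20 (not isolated)
Conditions: Cp2Zr(H)Cl, THF, rt; then I2, 0 °C
Reagents that add atoms: iodine, II
Why: Schwartz hydrozirconation adds Zr–H syn across the terminal alkyne with zirconium at the terminal carbon, much faster than it reacts with the internal styryl alkene, and iodinolysis with retention gives the E-alkenyl iodide.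

Step 13
Reactants: 14 (2S)-2,4-dimethyl-2-[(2R)-2-methylhex-5-en-1-yl]oxetane; 21 [(1E,5E)-6-iodohexa-1,5-dien-1-yl]benzene
Product: 23 (2S)-2,4-dimethyl-2-[(2R,7E,11E)-2-methyl-12-phenyldodeca-7,11-dien-1-yl]oxetane, via B-alkyl-9-borabicyclononane 22 (not isolated)
Conditions: 9-BBN-H, THF, 0 °C → rt; then 21, Pd(dppf)Cl2 (5 mol %), AsPh3, Cs2CO3, DMF–H2O, rt
Reagents that add atoms: none
Why: Anti-Markovnikov hydroboration of the terminal alkene followed by B-alkyl Suzuki–Miyaura coupling forms the C11–C12 bond, and because the alkenyl iodide couples with retention the C12=C13 alkene is obtained as the E isomer.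

Step 14
Reactants: 23 (2S)-2,4-dimethyl-2-[(2R,7E,11E)-2-methyl-12-phenyldodeca-7,11-dien-1-yl]oxetane
Product: 24 (4R,6R,11E,15E)-4-hydroperoxy-4,6-dimethyl-16-phenylhexadeca-11,15-dien-2-ol (both C2 epimers)
Conditions: H2O2 (anhydrous, in Et2O, excess), TMSOTf (20 mol %), Et2O, −78 → −20 °C
Reagents that add atoms: hydrogen peroxide, OO
Why: Lewis acid-promoted perhydrolysis of an oxetane: the silyl-activated ring is opened by hydrogen peroxide at the tertiary carbon, the C–O bond best able to bear positive charge, from the side opposite the departing oxygen, so the hydroperoxide is installed with inversion and the (S) tertiary ether becomes the (R) tertiary hydroperoxide.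

Step 15
Reactants: 24 (4R,6R,11E,15E)-4-hydroperoxy-4,6-dimethyl-16-phenylhexadeca-11,15-dien-2-ol
Product: 25 (4R,6R,11E,15E)-4-[(2-methoxypropan-2-yl)peroxy]-4,6-dimethyl-16-phenylhexadeca-11,15-dien-2-ol (both C2 epimers)
Conditions: 2-methoxypropene, PPTS (cat.), CH2Cl2, 0 °C; Et3N quench
Reagents that add atoms: 2-methoxypropene, COC(C)=C
Why: Acid-catalysed addition of the hydroperoxide to the enol ether gives the monoperoxyketal, the hydroperoxide (alpha-effect nucleophile with an unhindered terminal oxygen) reacting ahead of the secondary alcohol when about one equivalent of enol ether is used at low temperature and the acid is quenched promptly.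

Step 16
Reactants: 25 (4R,6R,11E,15E)-4-[(2-methoxypropan-2-yl)peroxy]-4,6-dimethyl-16-phenylhexadeca-11,15-dien-2-ol
Product: 26 (4R,6R,11E,15E)-4-[(2-methoxypropan-2-yl)peroxy]-4,6-dimethyl-16-phenylhexadeca-11,15-dien-2-one
Conditions: Dess–Martin periodinane, pyridine, CH2Cl2, 0 °C → rt
Reagents that add atoms: none
Why: Dess–Martin oxidation of the secondary alcohol to the methyl ketone under buffered, non-basic conditions that leave the peroxyketal intact; the adjacent peroxide-bearing centre is quaternary and cannot epimerise.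

Step 17
Reactants: 26 (4R,6R,11E,15E)-4-[(2-methoxypropan-2-yl)peroxy]-4,6-dimethyl-16-phenylhexadeca-11,15-dien-2-one
Product: 28 (4R,6R,11E,15E)-4-hydroperoxy-2,4,6-trimethyl-16-phenylhexadeca-1,11,15-triene, via peroxyketal triene 27 (not isolated)
Conditions: Ph3PCH3Br, KOtBu, THF, 0 °C; then 26, −78 → 0 °C; then AcOH–THF–H2O, rt
Reagents that add atoms: methyltriphenylphosphonium bromide, C[P+](c1ccccc1)(c1ccccc1)c1ccccc1.[Br-]
Why: Wittig methylenation of the methyl ketone installs the 2-methylallyl group, monoperoxyketals being tolerant of phosphorus ylides, and the aqueous acetic acid added afterwards hydrolyses the peroxyketal to release the free hydroperoxide.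

Step 18
Reactants: 28 (4R,6R,11E,15E)-4-hydroperoxy-2,4,6-trimethyl-16-phenylhexadeca-1,11,15-triene
Product: 29 methyl 2-[(3S,5R)-3,5-dimethyl-5-[(2R,7E,11E)-2-methyl-12-phenyldodeca-7,11-dien-1-yl]-1,2-dioxolan-3-yl]acetate
Conditions: Pd(OCOCF3)2 (10 mol %), 2,2'-(propane-2,2-diyl)bis(4,4-dimethyl-2-oxazoline) (12 mol %), p-benzoquinone (2 equiv), CO (1–4 atm), MeOH–CH2Cl2, −10 → 10 °C, dark
Reagents that add atoms: carbon monoxide, [C-]#[O+]; methanol, CO
Why: Proposed new method: divalent palladium should coordinate the electron-rich 1,1-disubstituted alkene of 28, the terminal oxygen of the C5 hydroperoxide should add to the substituted alkene carbon C3 in a 5-exo-trig oxypalladation that closes the 1,2-dioxolane (O2–C3 bond), and the resulting C2–palladium bond, which has no β-hydrogen because C3 is quaternary, should insert CO and be cleaved by methanol to the ester (C1–C2 bond) while benzoquinone returns zerovalent palladium to the divalent state. The closest known reaction types are the alkoxycarbonylative oxypalladation of hydroxy alkenes and the divalent-palladium-catalysed cyclisation of unsaturated hydroperoxides to cyclic peroxides, which ends by β-hydride elimination where this substrate cannot. The new C3 centre is controlled by the C5 stereocentre: in the envelope transition state the palladium-bearing methylene should lie anti to the branched C6 chain and syn to the C5 methyl, giving the 3S,5R ring in which the acetate arm and the chain are trans; if this 1,3-induction proves weak, a chiral bis(oxazoline) on palladium offers reagent control. The step needs site selectivity for the methallyl alkene over the C12 and C16 alkenes, which is secured by intramolecular delivery of the only nucleophile to an alkene three atoms away and by the higher electron density of the 1,1-disubstituted alkene, while attack at C3 and not C2 follows from the 5-exo geometry and the tertiary character of C3. Reversal of the oxypalladation is countered by CO pressure, and O–O cleavage by low-valent palladium is countered by excess quinone, the absence of phosphines and copper salts, and low temperature.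

Step 19
Reactants: 29 methyl 2-[(3S,5R)-3,5-dimethyl-5-[(2R,7E,11E)-2-methyl-12-phenyldodeca-7,11-dien-1-yl]-1,2-dioxolan-3-yl]acetate
Product: 30 2-[(3S,5R)-3,5-dimethyl-5-[(2R,7E,11E)-2-methyl-12-phenyldodeca-7,11-dien-1-yl]-1,2-dioxolan-3-yl]acetic acid
Conditions: LiOH·H2O, THF–H2O, 0 °C; then 1 M HCl to pH 4
Reagents that add atoms: lithium hydroxide, [Li+].[OH-]
Why: Saponification of the unhindered methyl ester by cold aqueous hydroxide, which dialkyl peroxides tolerate, should outpace enolate formation and β-elimination of the ring oxygen; no stereocentre is affected.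

Compound list
1 | (R)-citronellal, (3R)-3,7-dimethyloct-6-enal | C[C@H](CCC=C(C)C)CC=O | starting material
2 | (4R)-4,8-dimethylnon-7-en-1-yne | C[C@H](CCC=C(C)C)CC#C | intermediate
3 | dimethyl[(1E,4R)-2,4,8-trimethylnona-1,7-dien-1-yl]alane | C[C@H](CCC=C(C)C)C/C(C)=C/[Al](C)C | intermediate
4 | lithium butyldimethyl[(1E,4R)-2,4,8-trimethylnona-1,7-dien-1-yl]aluminate | [Li+].CCCC[Al-](C)(C)/C=C(\C)C[C@H](C)CCC=C(C)C | intermediate
5 | (2E,5R)-3,5,9-trimethyldeca-2,8-dien-1-ol | C[C@H](CCC=C(C)C)C/C(C)=C/CO | intermediate
6 | [(2S,3S)-3-[(2R)-2,6-dimethylhept-5-en-1-yl]-3-methyloxiran-2-yl]methanol | C[C@H](CCC=C(C)C)C[C@]1(C)O[C@H]1CO | intermediate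
7 | (2R,3S)-3-[(2R)-2,6-dimethylhept-5-en-1-yl]-3-methyloxirane-2-carbaldehyde | C[C@H](CCC=C(C)C)C[C@]1(C)O[C@H]1C=O | intermediate
8 | 1-[(2S,3S)-3-[(2R)-2,6-dimethylhept-5-en-1-yl]-3-methyloxiran-2-yl]ethan-1-ol, both carbinol epimers | C[C@H](CCC=C(C)C)C[C@]1(C)O[C@H]1C(C)O | intermediate
9 | (4S,6R)-4,6,10-trimethylundec-9-ene-2,4-diol, both C2 epimers | C[C@H](CCC=C(C)C)C[C@](C)(O)CC(C)O | intermediate
10 | (4S,6R)-4-hydroxy-4,6,10-trimethylundec-9-en-2-yl methanesulfonate, both C2 epimers | C[C@H](CCC=C(C)C)C[C@](C)(O)CC(C)OS(C)(=O)=O | intermediate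
11 | (2S)-2-[(2R)-2,6-dimethylhept-5-en-1-yl]-2,4-dimethyloxetane, both C4 epimers | C[C@H](CCC=C(C)C)C[C@]1(C)OC(C)C1 | intermediate
12 | 5-[(3R)-4-[(2S)-2,4-dimethyloxetan-2-yl]-3-methylbutyl]-3,3-dimethyl-1,2,4-trioxolane (ozonide) | CC1(C)OOC(CC[C@@H](C)C[C@]2(C)OC(C)C2)O1 | intermediate
13 | (4R)-5-[(2S)-2,4-dimethyloxetan-2-yl]-4-methylpentanal | C[C@H](CCC=O)C[C@]1(C)OC(C)C1 | intermediate
14 | (2S)-2,4-dimethyl-2-[(2R)-2-methylhex-5-en-1-yl]oxetane | C[C@H](CCC=C)C[C@]1(C)OC(C)C1 | intermediate
15 | trimethyl(prop-1-yn-1-yl)silane | CC#C[Si](C)(C)C | starting material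
16 | cinnamyl chloride, [(1E)-3-chloroprop-1-en-1-yl]benzene | ClC/C=C/c1ccccc1 | starting material
17 | 3-lithio-1-(trimethylsilyl)prop-1-yne | [Li]CC#C[Si](C)(C)C | intermediate
18 | trimethyl[(5E)-6-phenylhex-5-en-1-yn-1-yl]silane | C[Si](C)(C)C#CCC/C=C/c1ccccc1 | intermediate
19 | [(1E)-hex-1-en-5-yn-1-yl]benzene | C#CCC/C=C/c1ccccc1 | intermediate
20 | chlorobis(cyclopentadienyl)[(1E,5E)-6-phenylhexa-1,5-dien-1-yl]zirconium | Cl[Zr](/C=C/CC/C=C/c1ccccc1)(C1C=CC=C1)C1C=CC=C1 | intermediate
21 | [(1E,5E)-6-iodohexa-1,5-dien-1-yl]benzene | I/C=C/CC/C=C/c1ccccc1 | intermediate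
22 | 9-[(5R)-6-[(2S)-2,4-dimethyloxetan-2-yl]-5-methylhexyl]-9-borabicyclo[3.3.1]nonane | C[C@H](CCCCB1C2CCCC1CCC2)C[C@]1(C)OC(C)C1 | intermediate
23 | (2S)-2,4-dimethyl-2-[(2R,7E,11E)-2-methyl-12-phenyldodeca-7,11-dien-1-yl]oxetane, both C4 epimers | C[C@H](CCCC/C=C/CC/C=C/c1ccccc1)C[C@]1(C)OC(C)C1 | intermediate
24 | (4R,6R,11E,15E)-4-hydroperoxy-4,6-dimethyl-16-phenylhexadeca-11,15-dien-2-ol, both C2 epimers | C[C@H](CCCC/C=C/CC/C=C/c1ccccc1)C[C@@](C)(OO)CC(C)O | intermediate
25 | (4R,6R,11E,15E)-4-[(2-methoxypropan-2-yl)peroxy]-4,6-dimethyl-16-phenylhexadeca-11,15-dien-2-ol, both C2 epimers | C[C@H](CCCC/C=C/CC/C=C/c1ccccc1)C[C@@](C)(OOC(C)(C)OC)CC(C)O | intermediate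
26 | (4R,6R,11E,15E)-4-[(2-methoxypropan-2-yl)peroxy]-4,6-dimethyl-16-phenylhexadeca-11,15-dien-2-one | C[C@H](CCCC/C=C/CC/C=C/c1ccccc1)C[C@@](C)(OOC(C)(C)OC)CC(C)=O | intermediate
27 | (4R,6R,11E,15E)-4-[(2-methoxypropan-2-yl)peroxy]-2,4,6-trimethyl-16-phenylhexadeca-1,11,15-triene | C[C@H](CCCC/C=C/CC/C=C/c1ccccc1)C[C@@](C)(OOC(C)(C)OC)CC(C)=C | intermediate
28 | (4R,6R,11E,15E)-4-hydroperoxy-2,4,6-trimethyl-16-phenylhexadeca-1,11,15-triene | C[C@H](CCCC/C=C/CC/C=C/c1ccccc1)C[C@@](C)(OO)CC(C)=C | intermediate
29 | methyl 2-[(3S,5R)-3,5-dimethyl-5-[(2R,7E,11E)-2-methyl-12-phenyldodeca-7,11-dien-1-yl]-1,2-dioxolan-3-yl]acetate | C[C@H](CCCC/C=C/CC/C=C/c1ccccc1)C[C@]1(C)C[C@@](C)(CC(=O)OC)OO1 | intermediate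
30 | 2-[(3S,5R)-3,5-dimethyl-5-[(2R,7E,11E)-2-methyl-12-phenyldodeca-7,11-dien-1-yl]-1,2-dioxolan-3-yl]acetic acid (CNP0204107.3) | C[C@H](CCCC/C=C/CC/C=C/c1ccccc1)C[C@]1(C)C[C@@](C)(CC(=O)O)OO1 | target

Total step count: 19. Longest linear sequence: 16 steps (steps 1–9 and 13–19, from (R)-citronellal); the alkenyl iodide 21 is made in 3 steps (10–12) and joined in step 13.

Steps most likely to fail

Step 18 (proposed new method). The oxypalladation may revert faster than CO inserts. Low-valent palladium may reduce the O–O bond, so that the hydroperoxide is consumed as the oxidant. The catalyst may engage the remote alkenes, or the ring may close with poor facial selectivity at C3. The fallback uses known chemistry and sets out from ketone 26. Acidic methanol (HCl cat., MeOH, 0 °C) should remove the peroxyketal. The freed β-hydroperoxy ketone closes to the cyclic peroxyhemiketal, which exchanges with methanol to give (5R)-3-methoxy-3,5-dimethyl-5-[(2R,7E,11E)-2-methyl-12-phenyldodeca-7,11-dien-1-yl]-1,2-dioxolane F1 as both C3 epimers. Ionisation with TiCl4 in CH2Cl2 at −78 °C and capture of the ring peroxycarbenium ion by 1-methoxy-1-(trimethylsilyloxy)ethene is the established Lewis acid-mediated alkylation of 3-alkoxy-1,2-dioxolanes by silyl ketene acetals. It should give methyl ester 29 together with methyl 2-[(3R,5R)-3,5-dimethyl-5-[(2R,7E,11E)-2-methyl-12-phenyldodeca-7,11-dien-1-yl]-1,2-dioxolan-3-yl]acetate F2, to be separated by chromatography. The route is rejoined at 29.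

Step 17. The ylide may act as a base on the β-peroxy ketone, so that enolisation and β-elimination of the peroxide compete with addition to the carbonyl. The fallback sets out from ketone 26 and uses the non-basic titanium methylidene source Cp2Ti(μ-Cl)(μ-CH2)AlMe2 (Tebbe olefination; pyridine, THF–toluene, −40 → 0 °C). This is a cycloaddition–cycloreversion pathway that does not pass through an enolate. It should give peroxyketal triene 27, which is hydrolysed with aqueous acetic acid as in step 17. The route is rejoined at 27.

Step 14. The activated oxetane may ionise to a free tertiary cation, with loss of configuration at C5 or elimination to a homoallylic alcohol, and the silyl triflate may trigger acid-promoted reactions of the styryl diene. The fallback sets out from oxetane 23 and replaces electrophilic ionisation by metal-peroxo delivery: MoO2(acac)2-catalysed perhydrolysis with ethereal H2O2 at room temperature, a known near-neutral opening of tertiary oxetanes to 3-hydroperoxy alcohols. It should give 24 directly, and the route is rejoined at 24.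

Further compounds
F1 | step 18 | (5R)-3-methoxy-3,5-dimethyl-5-[(2R,7E,11E)-2-methyl-12-phenyldodeca-7,11-dien-1-yl]-1,2-dioxolane, both C3 epimers | C[C@H](CCCC/C=C/CC/C=C/c1ccccc1)C[C@]1(C)CC(C)(OC)OO1
F2 | step 18 | methyl 2-[(3R,5R)-3,5-dimethyl-5-[(2R,7E,11E)-2-methyl-12-phenyldodeca-7,11-dien-1-yl]-1,2-dioxolan-3-yl]acetate | C[C@H](CCCC/C=C/CC/C=C/c1ccccc1)C[C@]1(C)C[C@](C)(CC(=O)OC)OO1
F0 | step 17 | none | none
F0 | step 14 | none | none
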